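## Structural features

Ring atoms are written C(A1)–C(A5) for the cyclopentane and C(B1)–C(B6) for the cyclohexene, to keep them apart from compound labels. The target is a trichodiene-type core: ring A carries an exocyclic methylene on C(A1) and a methyl on the quaternary C(A5); ring B carries a methyl on the quaternary C(B1), a C(B3)=C(B4) double bond with a methyl on C(B4), and a caffeate ester on the allylic C(B5). The rings are joined only by the C(A5)–C(B1) bond, so two fully substituted stereocentres (both S) are adjacent. The third stereocentre, C(B5) (S), lies 1,3 to C(B1) across C(B6), with its oxygen trans to the C(B1) methyl. Fragile groups are the exocyclic alkene (acid moves it into the ring), the secondary allylic ester (ionisation, elimination), the cinnamate double bond and the free catechol (oxidation, base). The real difficulty is the bond between two quaternary stereocentres with no nearby functional group, and the transfer of absolute configuration to the remote C(B5). The key step exploits that C(A5) bears a methyl and stands 1,5 to C(A1) through C(A2)–C(A3)–C(A4), so a C(A5)–H methine of fixed configuration can be made quaternary by a carbenoid placed on C(A1). C(A1) is the ring carbon that will carry the methylene; the methylene carbon itself enters as the ester carbon, and C(B1) still has two identical arms at that stage.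

## Logic of the disconnections

35 ⇒ 30 + 33 (through 34). The acyl C–O bond of the ester is cut last because the catechol and the allylic ester are the most sensitive parts. This separates the terpenoid alcohol from a commodity acid, 31, which gives 33 in one operation. The forward acylation must take place at oxygen, so that C(B5) is retained, and the final unmasking must be near neutral.

30 ⇒ 27 (through 29 and 28). The C(B4)–CH3 bond is cut, because an enol triflate fixes the position of the trisubstituted alkene. Ring B goes back to a ketone with one α-oxygen. The forward step needs enolisation away from C(B5) and a methyl coupling that leaves the allylic oxygen alone.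

27 ⇒ 24 (through 26 and 25). The C(B5)–O bond is cut. Without it ring B is a cyclohexanone with two constitutionally identical arms, so C(B1) and C(B5) cease to be stereocentres together and only C(A5) remains. The forward oxygenation must pick one of two diastereotopic methylenes and one face. The D enantiomer of proline is required here; natural proline would build the mirror-image ring B.

24 ⇒ 16 (through 23, 20, 19 and 17). No skeletal bond is cut. The C(A1) methylene is traced to an ester on C(A1) and the C(A2) hydrogens to a ketone, which is the β-keto ester left by a carbenoid insertion. The forward sequence must remove the C(A2) oxygen and move the double bond to the exocyclic position while the ring-B ketone stays masked.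

16 ⇒ 15. The C(A1)–C(A5) bond is cut. This opens ring A and turns the quaternary stereocentre into a methine that can be bought. The forward step must be stereospecific (retention) and must select a hindered tertiary C–H bond.

15 ⇒ 12 + 13. The C(A1)–C(A2) bond is cut, and the diazo keto ester falls to an aldehyde and a diazoacetate. The forward step must join them and reach the ketone oxidation level without harming the diazo group or the ketal.

12 ⇒ 9 (through 10). The aldehyde carbon C(A2) is reconnected to an isopropylidene group, so the chain becomes that of a terpene aldehyde. The ring ketone must be protected before the alkene is cleaved.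

9 ⇒ 4 + 5 (through 8). The two Robinson bonds are cut: one C(B1)–CH2 bond, and the bond between the former aldehyde carbon and the ketone methyl. Ring B falls to an α-branched aldehyde and a four-carbon enone. The forward Michael addition must form a quaternary carbon next to a methine; its configuration does not matter because the centre becomes non-stereogenic.

4 ⇒ 1 (through 2). The C(B1)–CH3 bond is cut, leaving a chiral-pool aldehyde whose β-stereocentre is the future C(A5). The forward methylation must be a clean mono-alkylation of an enolisable aldehyde, which calls for the imine.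

## Other disconnections considered

Alternative 1: The cut removes C(B4)–C(B5) and C(B2)–C(B3), so ring B is traced to the cyclobutanone compound A1, in which C(B1) is the symmetric ring carbon 3, and the silyl alkyne compound A2.
- **Forward step.** Ni(cod)2 with a chiral phosphine would couple carbonyl and alkyne on zerovalent nickel, cleave one of the two diastereotopic C(B5)–CH2 bonds by β-carbon elimination and close the ring by reductive elimination, giving compound A3.
- **In favour.** C(B1) would be set in the same event that builds ring B. The C(B4) methyl and the C(B5) oxygen arrive in their final positions, so neither an enol triflate nor a hydroxyl protecting group is needed on ring B.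
- **Against.** C(A5) must first be made by a separate asymmetric step and carried into a hindered 3,3-disubstituted cyclobutanone. The ligand must choose between two bonds to a neopentyl-type carbon beside an existing stereocentre, with a matched or mismatched outcome. Hydride addition to the C(B5) ketone is expected to be steered by the axial C(B1) methyl toward the epimer with hydroxyl cis to that methyl, the opposite of the target, so reagent control or an inversion would be needed. Ring A still needs desilylation, oxidation and methylenation of a hindered ketone.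
- **Comparison.** On structure the alternative is the better of the two for the ring-B substitution pattern, and sets C(B1) during ring formation rather than by a later desymmetrisation. On mechanism the chosen insertion is a stereospecific reaction with close analogy, while a diastereoselective intermolecular insertion next to a quaternary stereocentre is less charted. On step economy the two should be about equal once the making of compound A1 is counted.

Alternative 2: The cut is the C(B1)–CH3 bond, disguised as the cyclopropane bonds C(B1)–CH2 and C(B6)–CH2 of compound A5, which comes from the allylic alcohol compound A4.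
- **Forward step.** Et2Zn and CH2I2 would deliver the methylene to the C(B1)=C(B6) alkene on the face of the C(B5) hydroxyl (hydroxyl-directed cyclopropanation).
- **In favour.** This is one of the most dependable substrate-directed reactions, even for hindered trisubstituted alkenes, and it relays configuration from C(B5) to C(B1) with high fidelity. An aromatic precursor makes the C(A5)–C(B1) bond easy to form.
- **Against.** In compound A5 the hydroxyl is cis to the future methyl, whereas the target has the oxygen trans to it. C(B5) must therefore be oxidised (needed anyway to open the ring reductively) and set a second time, with the facial bias noted under Alternative 1. After ring opening, C(B4) still lacks its methyl and the C(B3)=C(B4) alkene, which costs an α-methylation, a dehydrogenation and a 1,2-reduction. C(A5) again needs its own asymmetric step.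
- **Comparison.** On mechanism the alternative is the better of the two for control of C(B1): directed delivery is more predictable than a catalyst desymmetrisation whose sense is inferred. The two plans are equal in setting C(B1) after C(A5). On structure and step economy the alternative is worse, because the stereocentre that directs is then destroyed and the ring-B pattern is built stepwise afterwards.

Alternative 3: The cut removes C(B1)–C(B2) and C(A4)–C(A5) at once, tracing the product compound A7 to the acyclic enone compound A6.
- **Forward step.** A chelating Lewis acid (TiCl4 or Me2AlCl) would bind the ketone and the benzyloxy oxygen. The tetrasubstituted alkene would attack the enone terminus C(B2) through C(B1), closing ring B. The cation at C(A5) would be quenched by migration of a cyclobutanol ring bond, forming C(A4)–C(A5), closing ring A and leaving a ketone at C(A1).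
- **In favour.** Both quaternary stereocentres and both rings form in one anti addition across the alkene, and the Z geometry maps onto the required relative configuration. The C(B5) oxygen is present from the start with the correct configuration and steers the face. The ketones at C(A1) and C(B4) are where the methylene and the methyl are needed.
- **Against.** A geometrically pure Z tetrasubstituted alkene bearing a cyclobutanol is hard to make, and any E isomer becomes a diastereomer. Facial control rests on one chelated stereocentre. Proton loss, closure onto the carbonyl or enone polymerisation could intercept the cation. The two ketones of compound A7 must then be told apart, and the benzyl ether must be removed without hydrogenation.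
- **Comparison.** On step economy and convergence the alternative is clearly the better of the two, and it is the equal of the chosen plan in delivering C(B5) without inversion. On mechanism it is the less secure: the chosen plan splits the problem into a stereospecific insertion and a catalyst-controlled desymmetrisation, each with close analogy, while the cascade has no close model for a tetrasubstituted alkene ending in ring expansion.

Key step: step 8

Assumption: (S)-citronellal, D-proline, [(Ph3P)CuH]6 and methyl diazoacetate (as a stabilised solution) are taken as purchasable; metal-bound transients (enolates, the rhodium carbenoid, organopalladium species) are described within the steps and carry no number, whereas every neutral organic intermediate does.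

## Route

Step 1
Reactants: 1 (3S)-3,7-dimethyloct-6-enal [(S)-citronellal]
Product: 2 (1E,3S)-N-tert-butyl-3,7-dimethyloct-6-en-1-imine
Conditions: t-BuNH2, 4 Å MS, Et2O, 0 °C → rt
Reagents that add atoms: tert-butylamine, CC(C)(C)N
Why: Imine condensation of an unhindered aldehyde, driven by removal of water; no stereocentre is touched and no acid is present that could trigger cyclisation onto the alkene.

Step 2
Reactants: 2 (1E,3S)-N-tert-butyl-3,7-dimethyloct-6-en-1-imine
Product: 4 (3S)-2,3,7-trimethyloct-6-enal (both C2 epimers), via methylated imine 3 (not isolated)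
Conditions: LiN(i-Pr)2, THF, −78 → 0 °C; MeI, −78 °C → rt; then AcOH/NaOAc, H2O/pentane, rt
Reagents that add atoms: iodomethane, CI; water, O
Why: Metalloenamine (aza-enolate) alkylation gives clean mono-C-methylation where the free aldehyde would self-condense, and buffered hydrolysis releases the aldehyde. The new C2 centre is a mixture of no consequence, and the C3 stereocentre is not acidic.

Step 3
Reactants: 4 (3S)-2,3,7-trimethyloct-6-enal; 5 but-3-en-2-one
Product: 8 4-methyl-4-[(2S)-6-methylhept-5-en-2-yl]cyclohex-2-en-1-one (both C4 epimers), via Michael adduct 6 (not isolated), via aldol ketol 7 (not isolated)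
Conditions: KOH (cat.), EtOH, 0 °C → rt; then KOH, EtOH/H2O, 70 °C
Reagents that add atoms: none
Why: Robinson annulation: the aldehyde has one α-hydrogen, so Michael addition gives the quaternary carbon directly, and only the methyl ketone can then enolise onto the aldehyde to close and dehydrate the six-membered ring. The quaternary centre forms as a mixture that converges in step 4.

Step 4
Reactants: 8 4-methyl-4-[(2S)-6-methylhept-5-en-2-yl]cyclohex-2-en-1-one
Product: 9 4-methyl-4-[(2S)-6-methylhept-5-en-2-yl]cyclohexan-1-one
Conditions: [(Ph3P)CuH]6 (cat.), PPh3, H2 (20 bar), C6H6, rt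
Reagents that add atoms: none
Why: Copper hydride conjugate reduction is chemoselective for the enone over the isolated trisubstituted alkene. Saturating the ring makes C(B1) non-stereogenic, so both epimers of 8 give one compound.

Step 5
Reactants: 9 4-methyl-4-[(2S)-6-methylhept-5-en-2-yl]cyclohexan-1-one
Product: 10 8-methyl-8-[(2S)-6-methylhept-5-en-2-yl]-1,4-dioxaspiro[4.5]decane
Conditions: HOCH2CH2OH, PPTS (cat.), C6H6, reflux (Dean–Stark)
Reagents that add atoms: ethane-1,2-diol, OCCO
Why: Acid-catalysed ketalisation of an unhindered ketone with azeotropic removal of water; the pyridinium acid is mild enough to leave the trisubstituted alkene alone.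

Step 6
Reactants: 10 8-methyl-8-[(2S)-6-methylhept-5-en-2-yl]-1,4-dioxaspiro[4.5]decane
Product: 12 (4S)-4-(8-methyl-1,4-dioxaspiro[4.5]decan-8-yl)pentanal, via ozonide 11 (not isolated)
Conditions: O3, CH2Cl2, −78 °C; PPh3, −78 °C → rt
Reagents that add atoms: ozone, [O-][O+]=O
Why: Ozonolysis with reductive work-up cleaves the only alkene to the aldehyde and acetone; the ketal is inert under these neutral conditions.

Step 7
Reactants: 12 (4S)-4-(8-methyl-1,4-dioxaspiro[4.5]decan-8-yl)pentanal; 13 methyl 2-diazoacetate
Product: 15 methyl (6S)-2-diazo-6-(8-methyl-1,4-dioxaspiro[4.5]decan-8-yl)-3-oxoheptanoate, via diazo carbinol 14 (not isolated)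
Conditions: DBU (cat.), DMSO, rt; then IBX, rt
Reagents that add atoms: none
Why: Amidine-catalysed aldol-type addition of the diazoacetate to the aldehyde forms the C(A1)–C(A2) bond, and IBX then oxidises the diazo carbinol to the α-diazo-β-keto ester in the same flask. Neither stage is acidic, so the ketal and the diazo group survive.

Step 8
Reactants: 15 methyl (6S)-2-diazo-6-(8-methyl-1,4-dioxaspiro[4.5]decan-8-yl)-3-oxoheptanoate
Product: 16 methyl (1R,2S)-2-methyl-2-(8-methyl-1,4-dioxaspiro[4.5]decan-8-yl)-5-oxocyclopentane-1-carboxylate
Conditions: Rh2(OAc)4 (1 mol %), CH2Cl2, 40 °C (slow addition of 15)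
Reagents that add atoms: none
Why: Rh2(OAc)4 binds the diazo carbon of 15, N2 leaves, and an electrophilic rhodium carbenoid results at C(A1), flanked by ketone and ester. The carbenoid carbon inserts into the C(A5)–H bond through a three-centre transition state in which the C–C and C–H bonds form as the C–Rh bond breaks; the closest known reaction type is the dirhodium tetracarboxylate-catalysed 1,5 C–H insertion of α-diazo-β-keto esters into tertiary C–H bonds. Ring A closes in the 1,5-insertion mode: the chain C(A1)–C(A2)–C(A3)–C(A4)–C(A5) folds into a chair-like array that includes the migrating hydrogen, which is why a five-membered ring is preferred over four- or six-membered ones. C(A5) is controlled by the substrate, because insertion takes place at the front of the C–H bond and the S centre bought with 1 is carried over with retention. C(A1) forms as the epimerisable β-keto ester carbon, should settle with the ester trans to the bulky ring-B group, and is erased in step 10. The step needs site selectivity for a shielded methine; this is secured by the preference tertiary > secondary > primary, by the absence of any other C–H bond in a 1,5 relationship, and by the lack of hydrogen next to the carbenoid carbon. Slow addition at high dilution suppresses carbenoid dimerisation, and the ketal oxygens are too remote to reach the carbenoid through a small ring.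

Step 9
Reactants: 16 methyl (1R,2S)-2-methyl-2-(8-methyl-1,4-dioxaspiro[4.5]decan-8-yl)-5-oxocyclopentane-1-carboxylate
Product: 17 methyl (2S)-5-hydroxy-2-methyl-2-(8-methyl-1,4-dioxaspiro[4.5]decan-8-yl)cyclopentane-1-carboxylate (mixture at C1 and C5)
Conditions: NaBH4, MeOH, 0 °C
Reagents that add atoms: none
Why: Borohydride reduces the ring ketone but neither the ester nor the ketal; the configuration of the carbinol and of C(A1) is irrelevant because both are removed in step 10.

Step 10
Reactants: 17 methyl (2S)-5-hydroxy-2-methyl-2-(8-methyl-1,4-dioxaspiro[4.5]decan-8-yl)cyclopentane-1-carboxylate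
Product: 19 methyl (5R)-5-methyl-5-(8-methyl-1,4-dioxaspiro[4.5]decan-8-yl)cyclopent-1-ene-1-carboxylate, via mesylate 18 (not isolated)
Conditions: MsCl, Et3N, CH2Cl2, 0 °C; then DBU, rt
Reagents that add atoms: none
Why: Mesylation then E1cB elimination through the ester enolate places the alkene between C(A1) and C(A2), in conjugation. C(A5) is quaternary and cannot take part; the descriptor changes to R only through ligand priorities.

Step 11
Reactants: 19 methyl (5R)-5-methyl-5-(8-methyl-1,4-dioxaspiro[4.5]decan-8-yl)cyclopent-1-ene-1-carboxylate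
Product: 20 [(5R)-5-methyl-5-(8-methyl-1,4-dioxaspiro[4.5]decan-8-yl)cyclopent-1-en-1-yl]methanol
Conditions: i-Bu2AlH, CH2Cl2, −78 °C; aq. potassium sodium tartrate
Reagents that add atoms: none
Why: 1,2-Reduction of the conjugated ester by the aluminium hydride at low temperature gives the primary allylic alcohol; the dioxolane is stable under these conditions.

Step 12
Reactants: 20 [(5R)-5-methyl-5-(8-methyl-1,4-dioxaspiro[4.5]decan-8-yl)cyclopent-1-en-1-yl]methanol
Product: 23 8-methyl-8-[(1S)-1-methyl-2-methylidenecyclopentyl]-1,4-dioxaspiro[4.5]decane, via sulfonylhydrazine adduct 21 (not isolated), via allylic diazene 22 (not isolated)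
Conditions: 2-O2NC6H4SO2NHNH2, PPh3, DEAD, THF, −30 °C; then rt
Reagents that add atoms: none
Why: Reductive allylic transposition: Mitsunobu displacement of the primary allylic alcohol by the sulfonyl hydrazide, loss of the sulfinic acid on warming, then retro-ene loss of N2 from the diazene. Hydrogen is delivered to C(A2) and the double bond moves to the exocyclic position.

Step 13
Reactants: 23 8-methyl-8-[(1S)-1-methyl-2-methylidenecyclopentyl]-1,4-dioxaspiro[4.5]decane
Product: 24 4-methyl-4-[(1S)-1-methyl-2-methylidenecyclopentyl]cyclohexan-1-one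
Conditions: PPTS, acetone/H2O, 55 °C
Reagents that add atoms: water, O
Why: Mild acid hydrolysis of the dioxolane; the buffered pyridinium acid should not protonate the 1,1-disubstituted alkene, so the methylene stays exocyclic.

Step 14
Reactants: 24 4-methyl-4-[(1S)-1-methyl-2-methylidenecyclopentyl]cyclohexan-1-one
Product: 26 (2S,4S)-2-hydroxy-4-methyl-4-[(1S)-1-methyl-2-methylidenecyclopentyl]cyclohexan-1-one, via anilinooxy ketone 25 (not isolated)
Conditions: PhNO (slow addition), D-proline (20 mol %), DMF, 0 °C; then CuSO4·5H2O (cat.), MeOH, 0 °C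
Reagents that add atoms: nitrosobenzene, O=Nc1ccccc1
Why: Proline-catalysed α-aminoxylation (enamine catalysis, O-selective nitroso aldol) desymmetrises the ketone, and CuSO4 then cleaves the N–O bond. D-Proline directs oxygen to the enamine face that gives the S carbinol centre. Of the two diastereotopic methylenes, the one should react at which this face is anti to the pseudoaxial C(B1) methyl (the bulky cyclopentyl group sits pseudoequatorial), so C(B5) and C(B1) are set together with oxygen trans to the methyl.

Step 15
Reactants: 26 (2S,4S)-2-hydroxy-4-methyl-4-[(1S)-1-methyl-2-methylidenecyclopentyl]cyclohexan-1-one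
Product: 27 (2S,4S)-2-{[tert-butyl(dimethyl)silyl]oxy}-4-methyl-4-[(1S)-1-methyl-2-methylidenecyclopentyl]cyclohexan-1-one
Conditions: TBSCl, imidazole, DMF, rt
Reagents that add atoms: tert-butyl(chloro)dimethylsilane, CC(C)(C)[Si](C)(C)Cl
Why: Standard silylation of a secondary alcohol; prompt protection prevents ketol isomerisation and shields C(B5)–H from later deprotonation.

Step 16
Reactants: 27 (2S,4S)-2-{[tert-butyl(dimethyl)silyl]oxy}-4-methyl-4-[(1S)-1-methyl-2-methylidenecyclopentyl]cyclohexan-1-one
Product: 28 (4S,6S)-6-{[tert-butyl(dimethyl)silyl]oxy}-4-methyl-4-[(1S)-1-methyl-2-methylidenecyclopentyl]cyclohex-1-en-1-yl trifluoromethanesulfonate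
Conditions: KN(SiMe3)2, THF, −78 °C; PhNTf2, −78 → 0 °C
Reagents that add atoms: N-phenylbis(trifluoromethanesulfonimide), FC(F)(F)S(=O)(=O)N(c1ccccc1)S(=O)(=O)C(F)(F)F
Why: Kinetic deprotonation by the hindered amide at the unsubstituted methylene C(B3), then O-triflation of the potassium enolate (enol triflate formation). The silyloxy-bearing C(B5)–H is disfavoured sterically and electronically, so that centre is not touched.

Step 17
Reactants: 28 (4S,6S)-6-{[tert-butyl(dimethyl)silyl]oxy}-4-methyl-4-[(1S)-1-methyl-2-methylidenecyclopentyl]cyclohex-1-en-1-yl trifluoromethanesulfonate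
Product: 29 tert-butyl({(1S,5S)-2,5-dimethyl-5-[(1S)-1-methyl-2-methylidenecyclopentyl]cyclohex-2-en-1-yl}oxy)dimethylsilane
Conditions: MeZnCl, Pd(PPh3)4 (5 mol %), THF, 50 °C
Reagents that add atoms: methylzinc chloride, C[Zn]Cl
Why: Negishi cross-coupling of the alkenyl triflate under zerovalent palladium catalysis puts the methyl on C(B4) with the double bond fixed between C(B3) and C(B4); the silyl ether is too poor a leaving group to ionise.

Step 18
Reactants: 29 tert-butyl({(1S,5S)-2,5-dimethyl-5-[(1S)-1-methyl-2-methylidenecyclopentyl]cyclohex-2-en-1-yl}oxy)dimethylsilane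
Product: 30 (1S,5S)-2,5-dimethyl-5-[(1S)-1-methyl-2-methylidenecyclopentyl]cyclohex-2-en-1-ol
Conditions: Bu4NF, THF, rt
Reagents that add atoms: none
Why: Fluoride cleavage of the silyl ether at silicon; the non-acidic conditions avoid ionising the allylic alcohol, so C(B5) is retained.

Step 19
Reactants: 31 (2E)-3-(3,4-dihydroxyphenyl)prop-2-enoic acid (caffeic acid)
Product: 33 (2E)-3-{3,4-bis[tert-butyl(dimethyl)silyloxy]phenyl}prop-2-enoic acid, via silyl ester 32 (not isolated)
Conditions: TBSCl, imidazole, DMF, rt; then AcOH/THF/H2O, rt
Reagents that add atoms: tert-butyl(chloro)dimethylsilane, CC(C)(C)[Si](C)(C)Cl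
Why: Exhaustive silylation, then selective hydrolysis of the very labile silyl ester, leaves the two aryl silyl ethers and the free acid.

Step 20
Reactants: 30 (1S,5S)-2,5-dimethyl-5-[(1S)-1-methyl-2-methylidenecyclopentyl]cyclohex-2-en-1-ol; 33 (2E)-3-{3,4-bis[tert-butyl(dimethyl)silyloxy]phenyl}prop-2-enoic acid
Product: 34 (1S,5S)-2,5-dimethyl-5-[(1S)-1-methyl-2-methylidenecyclopentyl]cyclohex-2-en-1-yl (2E)-3-{3,4-bis[tert-butyl(dimethyl)silyloxy]phenyl}prop-2-enoate
Conditions: DCC, DMAP, CH2Cl2, 0 °C → rt
Reagents that add atoms: none
Why: Steglich esterification (carbodiimide activation, acyl transfer through the acylpyridinium) acylates the alcohol oxygen, so C(B5) keeps its configuration. The cinnamic acid cannot form a ketene and the E alkene is not touched.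

Step 21
Reactants: 34 (1S,5S)-2,5-dimethyl-5-[(1S)-1-methyl-2-methylidenecyclopentyl]cyclohex-2-en-1-yl (2E)-3-{3,4-bis[tert-butyl(dimethyl)silyloxy]phenyl}prop-2-enoate
Product: 35 (1S,5S)-2,5-dimethyl-5-[(1S)-1-methyl-2-methylidenecyclopentyl]cyclohex-2-en-1-yl (2E)-3-(3,4-dihydroxyphenyl)prop-2-enoate
Conditions: Bu4NF, AcOH, THF, 0 °C
Reagents that add atoms: none
Why: Fluoride removes the two aryl silyl ethers quickly. Acetic acid protonates the phenoxides as they form, which protects the allylic ester from acyl transfer and the catechol from oxidation.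

## Compound list

1 | (3S)-3,7-dimethyloct-6-enal, (S)-citronellal | CC(C)=CCC[C@H](C)CC=O | starting material
2 | (1E,3S)-N-tert-butyl-3,7-dimethyloct-6-en-1-imine | CC(C)=CCC[C@H](C)C/C=N/C(C)(C)C | intermediate
3 | (1E,3S)-N-tert-butyl-2,3,7-trimethyloct-6-en-1-imine (both C2 epimers) | CC(C)=CCC[C@H](C)C(C)/C=N/C(C)(C)C | intermediate (not isolated)
4 | (3S)-2,3,7-trimethyloct-6-enal (both C2 epimers) | CC(C)=CCC[C@H](C)C(C)C=O | intermediate
5 | but-3-en-2-one | CC(=O)C=C | starting material
6 | (3S)-2,3,7-trimethyl-2-(3-oxobutyl)oct-6-enal (both C2 epimers) | CC(C)=CCC[C@H](C)C(C)(CCC(C)=O)C=O | intermediate (not isolated)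
7 | 3-hydroxy-4-methyl-4-[(2S)-6-methylhept-5-en-2-yl]cyclohexan-1-one (diastereomer mixture) | CC(C)=CCC[C@H](C)C1(C)CCC(=O)CC1O | intermediate (not isolated)
8 | 4-methyl-4-[(2S)-6-methylhept-5-en-2-yl]cyclohex-2-en-1-one (both C4 epimers) | CC(C)=CCC[C@H](C)C1(C)CCC(=O)C=C1 | intermediate
9 | 4-methyl-4-[(2S)-6-methylhept-5-en-2-yl]cyclohexan-1-one | CC(C)=CCC[C@H](C)C1(C)CCC(=O)CC1 | intermediate
10 | 8-methyl-8-[(2S)-6-methylhept-5-en-2-yl]-1,4-dioxaspiro[4.5]decane | CC(C)=CCC[C@H](C)C1(C)CCC2(CC1)OCCO2 | intermediate
11 | 3,3-dimethyl-5-[(3S)-3-(8-methyl-1,4-dioxaspiro[4.5]decan-8-yl)butyl]-1,2,4-trioxolane | CC1(C)OOC(CC[C@H](C)C2(C)CCC3(CC2)OCCO3)O1 | intermediate (not isolated)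
12 | (4S)-4-(8-methyl-1,4-dioxaspiro[4.5]decan-8-yl)pentanal | O=CCC[C@H](C)C1(C)CCC2(CC1)OCCO2 | intermediate
13 | methyl 2-diazoacetate | COC(=O)C=[N+]=[N-] | starting material
14 | methyl (6S)-2-diazo-3-hydroxy-6-(8-methyl-1,4-dioxaspiro[4.5]decan-8-yl)heptanoate (both C3 epimers) | COC(=O)C(=[N+]=[N-])C(O)CC[C@H](C)C1(C)CCC2(CC1)OCCO2 | intermediate (not isolated)
15 | methyl (6S)-2-diazo-6-(8-methyl-1,4-dioxaspiro[4.5]decan-8-yl)-3-oxoheptanoate | COC(=O)C(=[N+]=[N-])C(=O)CC[C@H](C)C1(C)CCC2(CC1)OCCO2 | intermediate
16 | methyl (1R,2S)-2-methyl-2-(8-methyl-1,4-dioxaspiro[4.5]decan-8-yl)-5-oxocyclopentane-1-carboxylate | COC(=O)[C@H]1C(=O)CC[C@]1(C)C1(C)CCC2(CC1)OCCO2 | intermediate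
17 | methyl (2S)-5-hydroxy-2-methyl-2-(8-methyl-1,4-dioxaspiro[4.5]decan-8-yl)cyclopentane-1-carboxylate (mixture at C1 and C5) | COC(=O)C1C(O)CC[C@]1(C)C1(C)CCC2(CC1)OCCO2 | intermediate
18 | methyl (2S)-5-(methanesulfonyloxy)-2-methyl-2-(8-methyl-1,4-dioxaspiro[4.5]decan-8-yl)cyclopentane-1-carboxylate | COC(=O)C1C(OS(C)(=O)=O)CC[C@]1(C)C1(C)CCC2(CC1)OCCO2 | intermediate (not isolated)
19 | methyl (5R)-5-methyl-5-(8-methyl-1,4-dioxaspiro[4.5]decan-8-yl)cyclopent-1-ene-1-carboxylate | COC(=O)C1=CCC[C@]1(C)C1(C)CCC2(CC1)OCCO2 | intermediate
20 | [(5R)-5-methyl-5-(8-methyl-1,4-dioxaspiro[4.5]decan-8-yl)cyclopent-1-en-1-yl]methanol | OCC1=CCC[C@]1(C)C1(C)CCC2(CC1)OCCO2 | intermediate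
21 | N-{[(5R)-5-methyl-5-(8-methyl-1,4-dioxaspiro[4.5]decan-8-yl)cyclopent-1-en-1-yl]methyl}-2-nitrobenzenesulfonohydrazide | NN(CC1=CCC[C@]1(C)C1(C)CCC2(CC1)OCCO2)S(=O)(=O)c1ccccc1[N+](=O)[O-] | intermediate (not isolated)
22 | {[(5R)-5-methyl-5-(8-methyl-1,4-dioxaspiro[4.5]decan-8-yl)cyclopent-1-en-1-yl]methyl}diazene | N=NCC1=CCC[C@]1(C)C1(C)CCC2(CC1)OCCO2 | intermediate (not isolated)
23 | 8-methyl-8-[(1S)-1-methyl-2-methylidenecyclopentyl]-1,4-dioxaspiro[4.5]decane | C=C1CCC[C@]1(C)C1(C)CCC2(CC1)OCCO2 | intermediate
24 | 4-methyl-4-[(1S)-1-methyl-2-methylidenecyclopentyl]cyclohexan-1-one | C=C1CCC[C@]1(C)C1(C)CCC(=O)CC1 | intermediate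
25 | (2S,4S)-2-(anilinooxy)-4-methyl-4-[(1S)-1-methyl-2-methylidenecyclopentyl]cyclohexan-1-one | C=C1CCC[C@]1(C)[C@@]1(C)CCC(=O)[C@@H](ONc2ccccc2)C1 | intermediate (not isolated)
26 | (2S,4S)-2-hydroxy-4-methyl-4-[(1S)-1-methyl-2-methylidenecyclopentyl]cyclohexan-1-one | C=C1CCC[C@]1(C)[C@@]1(C)CCC(=O)[C@@H](O)C1 | intermediate
27 | (2S,4S)-2-{[tert-butyl(dimethyl)silyl]oxy}-4-methyl-4-[(1S)-1-methyl-2-methylidenecyclopentyl]cyclohexan-1-one | C=C1CCC[C@]1(C)[C@@]1(C)CCC(=O)[C@@H](O[Si](C)(C)C(C)(C)C)C1 | intermediate
28 | (4S,6S)-6-{[tert-butyl(dimethyl)silyl]oxy}-4-methyl-4-[(1S)-1-methyl-2-methylidenecyclopentyl]cyclohex-1-en-1-yl trifluoromethanesulfonate | C=C1CCC[C@]1(C)[C@@]1(C)CC=C(OS(=O)(=O)C(F)(F)F)[C@@H](O[Si](C)(C)C(C)(C)C)C1 | intermediate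
29 | tert-butyl({(1S,5S)-2,5-dimethyl-5-[(1S)-1-methyl-2-methylidenecyclopentyl]cyclohex-2-en-1-yl}oxy)dimethylsilane | C=C1CCC[C@]1(C)[C@@]1(C)CC=C(C)[C@@H](O[Si](C)(C)C(C)(C)C)C1 | intermediate
30 | (1S,5S)-2,5-dimethyl-5-[(1S)-1-methyl-2-methylidenecyclopentyl]cyclohex-2-en-1-ol | C=C1CCC[C@]1(C)[C@@]1(C)CC=C(C)[C@@H](O)C1 | intermediate
31 | (2E)-3-(3,4-dihydroxyphenyl)prop-2-enoic acid, caffeic acid | OC(=O)/C=C/c1ccc(O)c(O)c1 | starting material
32 | tert-butyl(dimethyl)silyl (2E)-3-{3,4-bis[tert-butyl(dimethyl)silyloxy]phenyl}prop-2-enoate | CC(C)(C)[Si](C)(C)OC(=O)/C=C/c1ccc(O[Si](C)(C)C(C)(C)C)c(O[Si](C)(C)C(C)(C)C)c1 | intermediate (not isolated)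
33 | (2E)-3-{3,4-bis[tert-butyl(dimethyl)silyloxy]phenyl}prop-2-enoic acid | OC(=O)/C=C/c1ccc(O[Si](C)(C)C(C)(C)C)c(O[Si](C)(C)C(C)(C)C)c1 | intermediate
34 | (1S,5S)-2,5-dimethyl-5-[(1S)-1-methyl-2-methylidenecyclopentyl]cyclohex-2-en-1-yl (2E)-3-{3,4-bis[tert-butyl(dimethyl)silyloxy]phenyl}prop-2-enoate | C=C1CCC[C@]1(C)[C@@]1(C)CC=C(C)[C@@H](OC(=O)/C=C/c2ccc(O[Si](C)(C)C(C)(C)C)c(O[Si](C)(C)C(C)(C)C)c2)C1 | intermediate
35 | (1S,5S)-2,5-dimethyl-5-[(1S)-1-methyl-2-methylidenecyclopentyl]cyclohex-2-en-1-yl (2E)-3-(3,4-dihydroxyphenyl)prop-2-enoate | C=C1CCC[C@]1(C)[C@@]1(C)CC=C(C)[C@@H](OC(=O)/C=C/c2ccc(O)c(O)c2)C1 | target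

## Step count and least certain steps

Total: 21 steps. Longest linear sequence: 20 steps (steps 1–18, 20 and 21, from 1 to 35); step 19 is a one-step branch from 31.

**Step 8 (key step).** The carbenoid may be consumed before it reaches the C(A5)–H bond, by dimerisation, by O–H insertion into traces of water, or by insertion into the more exposed ring-B methylene C–H bonds. The cause is that this methine is shielded by the fully substituted C(B1) next to it. The fallback changes the order of ring construction, so that insertion takes place before C(B1) becomes quaternary; it sets out from 4 and comes back at 24.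
- The aldehyde of 4 would be masked with ethylene glycol and PPTS as the dioxolane acetal F1.
- Ozonolysis would give, through the ozonide F2, the acetal aldehyde F3.
- DBU and IBX with 13 would give, through the diazo carbinol F4, the diazo keto ester F5.
- Rh2(OAc)4 would then insert into a methine whose neighbour is only a tertiary carbon, giving the cyclopentanone keto ester F6.
- The operations of steps 9–12 would follow: NaBH4 to the hydroxy ester F7; mesylation through the mesylate F8 and elimination to the enoate F9; i-Bu2AlH to the allylic alcohol F10; Mitsunobu transposition through the hydrazide adduct F11 and the diazene F12 to the methylene acetal F13.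
- PPTS in wet acetone would release the aldehyde F14.
- Robinson annulation with 5, through the Michael adduct F15 and the ketol F16, would build the second quaternary carbon as the enone F17.
- The copper hydride reduction of step 4 would give 24. The weak point of this fallback is the Michael addition that joins the two quaternary carbons.

**Step 14.** Discrimination between the two diastereotopic methylenes may be poor if the catalyst's facial preference and the preference for attack anti to the axial methyl reinforce each other less than assumed. Nitrosobenzene may also undergo an ene reaction with the exocyclic alkene or oxidise the ketone twice. The fallback sets out from 24 and comes back at 26. Diastereoselective deprotonation with a chiral lithium bis(1-phenylethyl)amide in the presence of Me3SiCl would give the silyl enol ether F18, the enantiomer of the base being chosen so that the C(B5) hydrogen is removed. MeLi would regenerate the lithium enolate regiospecifically, and 2-(benzenesulfonyl)-3-phenyloxaziridine would hydroxylate it anti to the axial methyl to give 26.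

**Step 3.** The Michael addition may be slow at the congested α-carbon, which has a methine as neighbour, so that the enone polymerises or the adduct reverts before ring closure. The fallback sets out from 4 and comes back at 6. The imine 3 would be re-formed from 4, lithiated with LiN(i-Pr)2 and C-alkylated with 2-(2-bromoethyl)-2-methyl-1,3-dioxolane to the imine ketal F19. Aqueous acid would cleave imine and ketal to 6, which KOH would cyclise to 8.

**Step 12.** The Mitsunobu displacement may be incomplete at the carbon flanked by the quaternary C(A5), or may proceed with allylic shift, which after loss of N2 would place the alkene in the ring. The fallback sets out from 20 and comes back at 23. Methyl chloroformate and pyridine would give the allylic carbonate F20. Pd(OAc)2, PBu3 and HCO2NH4 would then reduce it by formate hydrogenolysis of the π-allyl complex, which delivers hydride to the more substituted terminus C(A2) and leaves the exocyclic methylene.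

**Step 7.** The diazo aldol addition is reversible and the oxidation may lag behind, so the aldehyde may condense with itself under the amidine base. The fallback sets out from 12 and comes back at 15. SnCl2-catalysed homologation of 12 with 13 (Roskamp reaction) would give the β-keto ester F21, and Regitz diazo transfer with 4-acetamidobenzenesulfonyl azide and Et3N would convert it to 15.

## Further compounds

F1 | step 8 | 2-[(3S)-3,7-dimethyloct-6-en-2-yl]-1,3-dioxolane | CC(C)=CCC[C@H](C)C(C)C1OCCO1
F2 | step 8 | 3-[(3S)-4-(1,3-dioxolan-2-yl)-3-methylpentyl]-5,5-dimethyl-1,2,4-trioxolane | CC1(C)OOC(CC[C@H](C)C(C)C2OCCO2)O1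
F3 | step 8 | (4S)-5-(1,3-dioxolan-2-yl)-4-methylhexanal | O=CCC[C@H](C)C(C)C1OCCO1
F4 | step 8 | methyl (6S)-2-diazo-7-(1,3-dioxolan-2-yl)-3-hydroxy-6-methyloctanoate | COC(=O)C(=[N+]=[N-])C(O)CC[C@H](C)C(C)C1OCCO1
F5 | step 8 | methyl (6S)-2-diazo-7-(1,3-dioxolan-2-yl)-6-methyl-3-oxooctanoate | COC(=O)C(=[N+]=[N-])C(=O)CC[C@H](C)C(C)C1OCCO1
F6 | step 8 | methyl (1R,2R)-2-[1-(1,3-dioxolan-2-yl)ethyl]-2-methyl-5-oxocyclopentane-1-carboxylate | COC(=O)[C@H]1C(=O)CC[C@]1(C)C(C)C1OCCO1
F7 | step 8 | methyl (2R)-2-[1-(1,3-dioxolan-2-yl)ethyl]-5-hydroxy-2-methylcyclopentane-1-carboxylate | COC(=O)C1C(O)CC[C@]1(C)C(C)C1OCCO1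
F8 | step 8 | methyl (2R)-2-[1-(1,3-dioxolan-2-yl)ethyl]-5-(methanesulfonyloxy)-2-methylcyclopentane-1-carboxylate | COC(=O)C1C(OS(C)(=O)=O)CC[C@]1(C)C(C)C1OCCO1
F9 | step 8 | methyl (5R)-5-[1-(1,3-dioxolan-2-yl)ethyl]-5-methylcyclopent-1-ene-1-carboxylate | COC(=O)C1=CCC[C@]1(C)C(C)C1OCCO1
F10 | step 8 | {(5R)-5-[1-(1,3-dioxolan-2-yl)ethyl]-5-methylcyclopent-1-en-1-yl}methanol | OCC1=CCC[C@]1(C)C(C)C1OCCO1
F11 | step 8 | N-({(5R)-5-[1-(1,3-dioxolan-2-yl)ethyl]-5-methylcyclopent-1-en-1-yl}methyl)-2-nitrobenzenesulfonohydrazide | NN(CC1=CCC[C@]1(C)C(C)C1OCCO1)S(=O)(=O)c1ccccc1[N+](=O)[O-]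
F12 | step 8 | ({(5R)-5-[1-(1,3-dioxolan-2-yl)ethyl]-5-methylcyclopent-1-en-1-yl}methyl)diazene | N=NCC1=CCC[C@]1(C)C(C)C1OCCO1
F13 | step 8 | 2-{1-[(1R)-1-methyl-2-methylidenecyclopentyl]ethyl}-1,3-dioxolane | C=C1CCC[C@]1(C)C(C)C1OCCO1
F14 | step 8 | 2-[(1R)-1-methyl-2-methylidenecyclopentyl]propanal | C=C1CCC[C@]1(C)C(C)C=O
F15 | step 8 | 2-methyl-2-[(1S)-1-methyl-2-methylidenecyclopentyl]-5-oxohexanal | C=C1CCC[C@]1(C)C(C)(CCC(C)=O)C=O
F16 | step 8 | 3-hydroxy-4-methyl-4-[(1S)-1-methyl-2-methylidenecyclopentyl]cyclohexan-1-one | C=C1CCC[C@]1(C)C1(C)CCC(=O)CC1O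
F17 | step 8 | 4-methyl-4-[(1S)-1-methyl-2-methylidenecyclopentyl]cyclohex-2-en-1-one | C=C1CCC[C@]1(C)C1(C)CCC(=O)C=C1
F18 | step 14 | trimethyl({(4S)-4-methyl-4-[(1S)-1-methyl-2-methylidenecyclopentyl]cyclohex-1-en-1-yl}oxy)silane | C=C1CCC[C@]1(C)[C@@]1(C)CCC(O[Si](C)(C)C)=CC1
F19 | step 3 | (1E,3S)-N-tert-butyl-2,3,7-trimethyl-2-[2-(2-methyl-1,3-dioxolan-2-yl)ethyl]oct-6-en-1-imine | CC(C)=CCC[C@H](C)C(C)(CCC1(C)OCCO1)/C=N/C(C)(C)C
F20 | step 12 | [(5R)-5-methyl-5-(8-methyl-1,4-dioxaspiro[4.5]decan-8-yl)cyclopent-1-en-1-yl]methyl methyl carbonate | COC(=O)OCC1=CCC[C@]1(C)C1(C)CCC2(CC1)OCCO2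
F21 | step 7 | methyl (6S)-6-(8-methyl-1,4-dioxaspiro[4.5]decan-8-yl)-3-oxoheptanoate | COC(=O)CC(=O)CC[C@H](C)C1(C)CCC2(CC1)OCCO2
A1 | alternative 1 | 3-[(1R,2R)-2-{[tert-butyl(dimethyl)silyl]oxy}-1-methylcyclopentyl]-3-methylcyclobutan-1-one | CC(C)(C)[Si](C)(C)O[C@@H]1CCC[C@]1(C)C1(C)CC(=O)C1
A2 | alternative 1 | trimethyl(prop-1-yn-1-yl)silane | CC#C[Si](C)(C)C
A3 | alternative 1 | (5R)-5-[(1R,2R)-2-{[tert-butyl(dimethyl)silyl]oxy}-1-methylcyclopentyl]-2,5-dimethyl-3-(trimethylsilyl)cyclohex-2-en-1-one | CC(C)(C)[Si](C)(C)O[C@@H]1CCC[C@]1(C)[C@@]1(C)CC([Si](C)(C)C)=C(C)C(=O)C1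
A4 | alternative 2 | (1S)-3-[(6R)-6-methyl-1,4-dioxaspiro[4.4]nonan-6-yl]cyclohex-2-en-1-ol | O1CCOC12CCC[C@]2(C)C1=C[C@@H](O)CCC1
A5 | alternative 2 | (1R,2S,6R)-6-[(6R)-6-methyl-1,4-dioxaspiro[4.4]nonan-6-yl]bicyclo[4.1.0]heptan-2-ol | O1CCOC12CCC[C@]2(C)[C@@]12C[C@H]2[C@@H](O)CCC1
A6 | alternative 3 | (4S,6Z)-4-(benzyloxy)-7-(1-hydroxycyclobutyl)-6-methylocta-1,6-dien-3-one | C=CC(=O)[C@@H](OCc1ccccc1)C/C(C)=C(/C)C1(O)CCC1
A7 | alternative 3 | (2S,4S)-2-(benzyloxy)-4-methyl-4-[(1R)-1-methyl-2-oxocyclopentyl]cyclohexan-1-one | O=C1CCC[C@]1(C)[C@@]1(C)CCC(=O)[C@@H](OCc2ccccc2)C1
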